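**Retrosynthetic overview**
1. Target 22 ⇐ global desilylation of 21 ⇐ reductive removal of the C4 oxygen of 20 ⇐ C–B oxidation of chroman boronate 19.
2. 19 ⇐ one-step formal [4+2] that makes C2–C3 and C4–C4a, between the aryl oxocarbenium ion from α-acetoxy ether 11 and the chiral (E)-2-alkoxyvinyl boronate 17.
3. Enabling feature: O1 is an aryl benzyl ether oxygen. Ionised at benzylic C2, O1=C2 together with C8a=C4a of ring A is a cationic 2-oxadiene, and C3–C4 can come as an enol ether with a removable oxygen on C4 and boron on C3 as the latent 3-OH.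
4. Ring A (phloroglucinol, prenyl para to the future O1, so both ortho carbons are equivalent and only the 6-prenyl isomer can form) and ring B (3,4-dihydroxybenzoic acid) are bought; ring C is the only ring made, in the key step.
5. 11 ⇐ aryl ester 9 ⇐ phenol 5 + acid 8; 17 ⇐ ynol ether 16 ⇐ (1S,2R)-2-phenylcyclohexanol 12 + trichloroethylene 13.

Key step: step 9

Assumption: the (1S,2R)-2-phenylcyclohexyl group of 17 is taken to cover the enol ether face that would lead to the 2S,3R series (s-trans enol ether, phenyl over one face); should the induction run the other way, the (1R,2S) alcohol is used and nothing else changes.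

Abbreviations: TBS = tert-butyldimethylsilyl; prenyl = 3-methylbut-2-en-1-yl; Bpin = 4,4,5,5-tetramethyl-1,3,2-dioxaborolan-2-yl.

**Route**

Step 1
Reactants: 1 phloroglucinol (benzene-1,3,5-triol); 2 2-methylbut-3-en-2-ol
Product: 3 2-prenylbenzene-1,3,5-triol (2-prenylphloroglucinol)
Conditions: BF3·OEt2 (0.5 equiv), 1,4-dioxane, rt, 1 in excess
Reagents that add atoms: none
Why: Friedel–Crafts C-alkylation in which BF3 ionises the tertiary allylic alcohol to the dimethylallyl cation, which the electron-rich triol should capture at its primary terminus to give the linear prenyl group, the excess of 1 limiting double alkylation.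

Step 2
Reactants: 3 2-prenylphloroglucinol
Product: 4 1,3,5-tris(TBS-oxy)-2-prenylbenzene
Conditions: TBSCl (3.6 equiv), imidazole, DMF, rt
Reagents that add atoms: tert-butyldimethylsilyl chloride (TBSCl), CC(C)(C)[Si](C)(C)Cl
Why: Imidazole-promoted silyl ether formation should protect all three phenols.

Step 3
Reactants: 4 1,3,5-tris(TBS-oxy)-2-prenylbenzene
Product: 5 3,5-bis(TBS-oxy)-4-prenylphenol
Conditions: Cs2CO3 (0.5 equiv), DMF/H2O (10:1), 0 °C, stopped after loss of one silyl group
Reagents that add atoms: none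
Why: Base-mediated cleavage of an aryl silyl ether, in which attack at silicon should be fastest at the silyl ether para to the prenyl group, the only one without an ortho substituent; this frees the oxygen that becomes O1.

Step 4
Reactants: 6 3,4-dihydroxybenzoic acid
Product: 8 3,4-bis(TBS-oxy)benzoic acid, via silyl ester 7 (not isolated)
Conditions: TBSCl (3.5 equiv), imidazole, DMF, rt; then AcOH/THF/H2O, rt
Reagents that add atoms: tert-butyldimethylsilyl chloride (TBSCl), CC(C)(C)[Si](C)(C)Cl
Why: Exhaustive silylation followed by selective hydrolysis of the far more labile silyl ester, the aryl silyl ethers being stable to aqueous acetic acid.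

Step 5
Reactants: 5 3,5-bis(TBS-oxy)-4-prenylphenol; 8 3,4-bis(TBS-oxy)benzoic acid
Product: 9 3,5-bis(TBS-oxy)-4-prenylphenyl 3,4-bis(TBS-oxy)benzoate
Conditions: DCC, DMAP (cat.), CH2Cl2, 0 °C to rt
Reagents that add atoms: none
Why: Steglich esterification (DCC activation, DMAP acyl transfer) of an unhindered phenol, which joins rings A and B through the future O1.

Step 6
Reactants: 9 aryl ester
Product: 11 [3,4-bis(TBS-oxy)phenyl][3,5-bis(TBS-oxy)-4-prenylphenoxy]methyl acetate (racemic α-acetoxy ether), via aluminium hemiacetal 10 (not isolated)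
Conditions: i-Bu2AlH (DIBAL-H), CH2Cl2, −78 °C; then pyridine, DMAP, Ac2O, −78 to 0 °C
Reagents that add atoms: acetic anhydride, CC(=O)OC(C)=O
Why: Reductive acetylation of an ester, in which hydride addition at −78 °C should give a tetrahedral aluminium hemiacetal that is acetylated in place; the new acetal centre is racemic, which is without consequence because it becomes planar in step 9.

Step 7
Reactants: 12 (1S,2R)-2-phenylcyclohexan-1-ol; 13 trichloroethylene
Product: 16 (1S,2R)-2-phenylcyclohexyl ethynyl ether, via dichlorovinyl ether 14 (not isolated), via lithium alkynyl ether 15 (not isolated)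
Conditions: KH, THF, 0 °C to rt; then n-BuLi (2.5 equiv), −78 to −40 °C; then MeOH, −78 °C to rt
Reagents that add atoms: none
Why: Ynol ether synthesis in which the alkoxide adds to dichloroacetylene formed from 13, and n-BuLi then effects elimination and chlorine–lithium exchange; the stereocentres of 12 are not touched.

Step 8
Reactants: 16 (1S,2R)-2-phenylcyclohexyl ethynyl ether
Product: 17 (E)-2-[(1S,2R)-2-phenylcyclohexyloxy]ethenyl-Bpin
Conditions: pinacolborane (HBpin), Cp2Zr(H)Cl (5 mol%), CH2Cl2, rt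
Reagents that add atoms: pinacolborane, CC1(C)OBOC1(C)C
Why: Cp2Zr(H)Cl-catalysed syn-hydroboration of a terminal alkyne should place boron on the terminal carbon, β to oxygen, and give the (E)-alkenyl boronate.

Step 9
Reactants: 11 α-acetoxy ether; 17 (E)-2-alkoxyvinyl boronate
Product: 19 (2S,3S,4S)-5,7-bis(TBS-oxy)-2-[3,4-bis(TBS-oxy)phenyl]-6-prenyl-4-[(1S,2R)-2-phenylcyclohexyloxy]-3-Bpin-chroman (2,3-trans and 3,4-trans), via aryl oxocarbenium triflate 18 (not isolated)
Conditions: TMSOTf (1.2 equiv), 2,6-di-tert-butyl-4-methylpyridine (1.5 equiv), 17 (1.5 equiv), 4 Å molecular sieves, CH2Cl2, −78 °C; Et3N quench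
Reagents that add atoms: none
Why: Proposed new method: TMSOTf should remove acetate from 11 to give the (E)-aryl oxocarbenium ion 18, a cationic 2-oxadiene (C4a=C8a of ring A, O1, C2), whose C2 is attacked by the boron-bearing β-carbon of enol ether 17 (C2–C3), and the alkoxy-stabilised cation then formed at C4 is captured by the ortho carbon of ring A (C4–C4a, the proton going to the pyridine base); the closest known reaction type is the oxa-Povarov reaction of aryl oxocarbenium ions with vinyl ethers and styrenes, extended here to a β-boryl enol ether that carries a chiral alkoxy group. Ring C closes by a 6-exo-trig attack of the arene carbon on the exocyclic C4=O+ bond (Friedel–Crafts), so the whole event is a stepwise inverse-demand [4+2] cycloaddition. C2 and C3 are set in the first bond formation: the (E) geometry of both partners and the endo position of the alkoxy group, as in Povarov reactions of (E)-β-substituted enol derivatives, should place aryl, boron and alkoxy all equatorial (2,3-trans, 3,4-trans), and the absolute sense is controlled by the 2-phenylcyclohexyl group, whose phenyl ring covers one face of the enol ether. The step needs regioselectivity (oxygen on C4, boron on C3), which the polarity of the enol ether secures, and positional selectivity on ring A, which is no issue because the two ortho carbons of the 4-prenyl-3,5-disilyloxyphenyl ether are equivalent, so only the 6-prenyl chroman can form. The hindered base keeps triflic acid away from the prenyl group and the C–B bond, and any minor diastereomer is removed by chromatography, so one enantiomeric series is carried on.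

Step 10
Reactants: 19 chroman boronate
Product: 20 (2R,3S,4R)-5,7-bis(TBS-oxy)-2-[3,4-bis(TBS-oxy)phenyl]-6-prenyl-4-[(1S,2R)-2-phenylcyclohexyloxy]chroman-3-ol
Conditions: NaBO3·4H2O, THF/H2O, 0 °C to rt
Reagents that add atoms: sodium perborate (NaBO3), [Na+].[O-]OB=O
Why: Oxidation of a secondary alkyl boronate, in which C3 migrates from boron to oxygen with retention, so the 3-OH should inherit the trans relation to the 2-aryl group; the prenyl alkene is inert to perborate.

Step 11
Reactants: 20 4-alkoxy chroman-3-ol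
Product: 21 (2R,3S)-5,7-bis(TBS-oxy)-2-[3,4-bis(TBS-oxy)phenyl]-6-prenylchroman-3-ol
Conditions: Et3SiH (5 equiv), BF3·OEt2 (1.5 equiv), CH2Cl2, −78 to −30 °C; aqueous NaHCO3
Reagents that add atoms: none
Why: Ionic hydrogenation of a benzylic ether, in which the Lewis acid ionises the C4–O bond (cation stabilised by the three ring-A oxygens) and Et3SiH delivers hydride, the laboratory counterpart of the reductive step that turns a leucoanthocyanidin into catechin; C2 and C3 are untouched, the C4 stereocentre and the auxiliary are removed together.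

Step 12
Reactants: 21 tetrasilyl ether
Product: 22 6-prenylcatechin, (2R,3S)-2-(3,4-dihydroxyphenyl)-6-prenylchromane-3,5,7-triol
Conditions: Et3N·3HF, THF, rt, argon
Reagents that add atoms: none
Why: Fluoride cleavage of the four aryl silyl ethers under buffered, non-oxidising conditions that should leave the prenyl alkene, the catechol and both stereocentres unchanged.

**Compound list**
1 | phloroglucinol | Oc1cc(O)cc(O)c1 | starting material
2 | 2-methylbut-3-en-2-ol | CC(C)(O)C=C | starting material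
3 | 2-prenylbenzene-1,3,5-triol | CC(C)=CCc1c(O)cc(O)cc1O | intermediate
4 | 1,3,5-tris(TBS-oxy)-2-prenylbenzene | CC(C)=CCc1c(O[Si](C)(C)C(C)(C)C)cc(O[Si](C)(C)C(C)(C)C)cc1O[Si](C)(C)C(C)(C)C | intermediate
5 | 3,5-bis(TBS-oxy)-4-prenylphenol | CC(C)=CCc1c(O[Si](C)(C)C(C)(C)C)cc(O)cc1O[Si](C)(C)C(C)(C)C | intermediate
6 | 3,4-dihydroxybenzoic acid | OC(=O)c1ccc(O)c(O)c1 | starting material
7 | TBS 3,4-bis(TBS-oxy)benzoate (not isolated) | CC(C)(C)[Si](C)(C)OC(=O)c1ccc(O[Si](C)(C)C(C)(C)C)c(O[Si](C)(C)C(C)(C)C)c1 | intermediate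
8 | 3,4-bis(TBS-oxy)benzoic acid | OC(=O)c1ccc(O[Si](C)(C)C(C)(C)C)c(O[Si](C)(C)C(C)(C)C)c1 | intermediate
9 | 3,5-bis(TBS-oxy)-4-prenylphenyl 3,4-bis(TBS-oxy)benzoate | CC(C)=CCc1c(O[Si](C)(C)C(C)(C)C)cc(OC(=O)c2ccc(O[Si](C)(C)C(C)(C)C)c(O[Si](C)(C)C(C)(C)C)c2)cc1O[Si](C)(C)C(C)(C)C | intermediate
10 | diisobutylaluminium hemiacetal of 9 (not isolated, racemic) | CC(C)=CCc1c(O[Si](C)(C)C(C)(C)C)cc(OC(O[Al](CC(C)C)CC(C)C)c2ccc(O[Si](C)(C)C(C)(C)C)c(O[Si](C)(C)C(C)(C)C)c2)cc1O[Si](C)(C)C(C)(C)C | intermediate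
11 | [3,4-bis(TBS-oxy)phenyl][3,5-bis(TBS-oxy)-4-prenylphenoxy]methyl acetate (racemic) | CC(C)=CCc1c(O[Si](C)(C)C(C)(C)C)cc(OC(OC(C)=O)c2ccc(O[Si](C)(C)C(C)(C)C)c(O[Si](C)(C)C(C)(C)C)c2)cc1O[Si](C)(C)C(C)(C)C | intermediate
12 | (1S,2R)-2-phenylcyclohexan-1-ol | O[C@H]1CCCC[C@@H]1c1ccccc1 | starting material
13 | trichloroethylene | ClC=C(Cl)Cl | starting material
14 | (1S,2R)-2-phenylcyclohexyl (E)-1,2-dichlorovinyl ether (not isolated) | Cl/C=C(/Cl)O[C@H]1CCCC[C@@H]1c1ccccc1 | intermediate
15 | lithium acetylide of 16 (not isolated) | [Li]C#CO[C@H]1CCCC[C@@H]1c1ccccc1 | intermediate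
16 | (1S,2R)-2-phenylcyclohexyl ethynyl ether | C#CO[C@H]1CCCC[C@@H]1c1ccccc1 | intermediate
17 | 2-[(E)-2-{[(1S,2R)-2-phenylcyclohexyl]oxy}ethenyl]-4,4,5,5-tetramethyl-1,3,2-dioxaborolane | CC1(C)OB(/C=C/O[C@H]2CCCC[C@@H]2c2ccccc2)OC1(C)C | intermediate
18 | (E)-aryl oxocarbenium triflate from 11 (not isolated) | CC(C)=CCc1c(O[Si](C)(C)C(C)(C)C)cc([O+]=Cc2ccc(O[Si](C)(C)C(C)(C)C)c(O[Si](C)(C)C(C)(C)C)c2)cc1O[Si](C)(C)C(C)(C)C.[O-]S(=O)(=O)C(F)(F)F | intermediate
19 | (2S,3S,4S)-chroman boronate, 2,3-trans and 3,4-trans (the letters at C2 and C4 differ from 20 only because boron ranks below carbon) | CC(C)=CCc1c(O[Si](C)(C)C(C)(C)C)cc2c(c1O[Si](C)(C)C(C)(C)C)[C@@H](O[C@H]3CCCC[C@@H]3c3ccccc3)[C@H](B3OC(C)(C)C(C)(C)O3)[C@@H](c1ccc(O[Si](C)(C)C(C)(C)C)c(O[Si](C)(C)C(C)(C)C)c1)O2 | intermediate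
20 | (2R,3S,4R)-5,7-bis(TBS-oxy)-2-[3,4-bis(TBS-oxy)phenyl]-6-prenyl-4-{[(1S,2R)-2-phenylcyclohexyl]oxy}chroman-3-ol | CC(C)=CCc1c(O[Si](C)(C)C(C)(C)C)cc2c(c1O[Si](C)(C)C(C)(C)C)[C@@H](O[C@H]3CCCC[C@@H]3c3ccccc3)[C@H](O)[C@@H](c1ccc(O[Si](C)(C)C(C)(C)C)c(O[Si](C)(C)C(C)(C)C)c1)O2 | intermediate
21 | (2R,3S)-5,7-bis(TBS-oxy)-2-[3,4-bis(TBS-oxy)phenyl]-6-prenylchroman-3-ol | CC(C)=CCc1c(O[Si](C)(C)C(C)(C)C)cc2c(c1O[Si](C)(C)C(C)(C)C)C[C@H](O)[C@@H](c1ccc(O[Si](C)(C)C(C)(C)C)c(O[Si](C)(C)C(C)(C)C)c1)O2 | intermediate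
22 | 6-prenylcatechin, (2R,3S)-2-(3,4-dihydroxyphenyl)-6-(3-methylbut-2-en-1-yl)chromane-3,5,7-triol | CC(C)=CCc1c(O)cc2c(c1O)C[C@H](O)[C@@H](c1ccc(O)c(O)c1)O2 | target

Total step count: 12. Longest linear sequence: 9 steps (steps 1, 2, 3, 5, 6, 9, 10, 11, 12).

**Steps most likely to fail, with fallbacks**

1. Step 9 (Proposed new method). The boron-bearing carbon of 17 may be too weak a π-nucleophile, the β-boryl cation may lose boron before the ring closes, or the facial selectivity may be low. The fallback uses known reaction types, sets out from 11 and returns at 21. Alcohol 12 is vinylated with ethyl vinyl ether and Hg(OAc)2 (cat.) to (1S,2R)-2-phenylcyclohexyl vinyl ether F1. The oxa-Povarov reaction of 11 with this parent vinyl ether, under the conditions of step 9, should give the 2,4-cis 4-alkoxyflavan F2, whose diastereomers are separable. Camphorsulfonic acid (cat.) in warm toluene eliminates 2-phenylcyclohexanol to give the (2S)-flav-3-ene F3. Hydroboration with 9-BBN, anti to the 2-aryl group, with boron at C3 and much slower at the trisubstituted prenyl alkene, gives the 9-BBN adduct F4, and NaBO3 oxidation of it gives 21.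

2. Step 6. The aluminium hemiacetal of an aryl ester may collapse to aldehyde and aryloxide before it is acetylated, with over-reduction to follow. The fallback sets out from 5 and returns at 11. 3,4-Dihydroxybenzaldehyde is silylated (TBSCl, imidazole) to 3,4-bis(TBS-oxy)benzaldehyde F5. Acetyl chloride with ZnCl2 (cat.) adds across the carbonyl group to give chloro[3,4-bis(TBS-oxy)phenyl]methyl acetate F6. O-Alkylation of phenol 5 with this α-chloroalkyl ester (i-Pr2NEt, CH2Cl2, −40 °C) gives 11 by substitution instead of ester reduction.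

3. Step 3. Cleavage may occur at one of the two flanked silyl ethers, or a second silyl group may be lost. The fallback sets out from 3 and returns at 9. Triol 3 is esterified directly with acid 8 (DCC, DMAP, low temperature), the bulky acylpyridinium intermediate reacting at the only hydroxyl without an ortho substituent, to give 3,5-dihydroxy-4-prenylphenyl 3,4-bis(TBS-oxy)benzoate F7. Silylation of the two remaining phenols (TBSCl, imidazole) gives 9, so the differentiation rests on acylation and not on desilylation.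

Further compounds
F1 | step 9 | (1S,2R)-2-phenylcyclohexyl vinyl ether | C=CO[C@H]1CCCC[C@@H]1c1ccccc1
F2 | step 9 | (2S,4S)-5,7-bis(TBS-oxy)-2-[3,4-bis(TBS-oxy)phenyl]-6-prenyl-4-{[(1S,2R)-2-phenylcyclohexyl]oxy}chroman (2,4-cis) | CC(C)=CCc1c(O[Si](C)(C)C(C)(C)C)cc2c(c1O[Si](C)(C)C(C)(C)C)[C@@H](O[C@H]3CCCC[C@@H]3c3ccccc3)C[C@@H](c1ccc(O[Si](C)(C)C(C)(C)C)c(O[Si](C)(C)C(C)(C)C)c1)O2
F3 | step 9 | (2S)-5,7-bis(TBS-oxy)-2-[3,4-bis(TBS-oxy)phenyl]-6-prenyl-2H-chromene | CC(C)=CCc1c(O[Si](C)(C)C(C)(C)C)cc2c(c1O[Si](C)(C)C(C)(C)C)C=C[C@@H](c1ccc(O[Si](C)(C)C(C)(C)C)c(O[Si](C)(C)C(C)(C)C)c1)O2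
F4 | step 9 | 9-[(2,3-trans)-flavan-3-yl]-9-borabicyclo[3.3.1]nonane adduct of F3 | CC(C)=CCc1c(O[Si](C)(C)C(C)(C)C)cc2c(c1O[Si](C)(C)C(C)(C)C)C[C@H](B3C4CCCC3CCC4)[C@@H](c1ccc(O[Si](C)(C)C(C)(C)C)c(O[Si](C)(C)C(C)(C)C)c1)O2
F5 | step 6 | 3,4-bis(TBS-oxy)benzaldehyde | O=Cc1ccc(O[Si](C)(C)C(C)(C)C)c(O[Si](C)(C)C(C)(C)C)c1
F6 | step 6 | chloro[3,4-bis(TBS-oxy)phenyl]methyl acetate (racemic) | CC(=O)OC(Cl)c1ccc(O[Si](C)(C)C(C)(C)C)c(O[Si](C)(C)C(C)(C)C)c1
F7 | step 3 | 3,5-dihydroxy-4-prenylphenyl 3,4-bis(TBS-oxy)benzoate | CC(C)=CCc1c(O)cc(OC(=O)c2ccc(O[Si](C)(C)C(C)(C)C)c(O[Si](C)(C)C(C)(C)C)c2)cc1O
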